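**Plan**

1. Retrosynthesis: the 12-membered ring (C11–C7=C6–C5=C4–C15, twice) is cut at both C4–C15 bonds, giving two identical halves with a C4 triflate and a C15 zinc reagent (Negishi head-to-tail cyclodimerisation).
2. In each half, C11–C15 (hydroxymethylation of a lactone enolate) and C7–C11 (Reformatsky–Negishi coupling) are cut next, and the ring oxygen is moved back from C8 to C9.
3. Core disconnection: C3–C1 and C3–C2. The bicyclo[3.1.0]hex-2-ene (cyclopropane C1–C2–C3 fused to cyclopentene C1, C3, C4, C5, C10) is an isomer of a 1,5-enyne with vinyl on quaternary C10 and ethynyl on C5; the C5 acetate ends on C4 and becomes the handle for C4–C15.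
4. Forward: the six-membered ring comes from 2-methylcyclohexane-1,3-dione; platinum closes cyclopentene and cyclopropane together; the six-membered ring is then oxidised (C9→C8 oxygen transposition, C6=C7), a temporary γ-lactone (C12–O–C8) is built and opened, and the macrocycle closes last.
5. Stereochemistry: C10 from a CBS desymmetrisation; C1/C3 from C10 in the platinum step; C9 from hydroboration anti to the C14 methyl; C11 from alkylation on the lactone face anti to C9 (C8 is set by Luche reduction and later returned to a ketone).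

Key step: step 6

Remark on numbering: each half carries lindenane numbers (C14 = methyl on C10; C12, C13 = ester carbon and methyl on C11; C15 = CH2 on C4). "Tricycle" means the C1–C10/C14 core with H-1 and H-3 α, the cyclopropane CH2 (C2) and the C14 methyl β; β is the face of the C14 methyl.

Assumption: in step 3 hydride enters anti to the vinyl group (OH cis to vinyl); if it entered anti to methyl instead, the other catalyst enantiomer would give the same C10 configuration.

**Route**

Step 1
Reactants: 1 2-methylcyclohexane-1,3-dione; 2 phenyl vinyl sulfoxide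
Product: 3 2-methyl-2-[2-(phenylsulfinyl)ethyl]cyclohexane-1,3-dione (racemic at sulfur)
Conditions: DBU (0.2 equiv), MeCN, 60 °C
Reagents that add atoms: none
Why: Michael addition of the soft dione enolate to the vinyl sulfoxide (a vinyl-cation equivalent) stops after one addition because the product has no acidic C–H between the carbonyls, and the weak amidine base avoids retro-Claisen opening.

Step 2
Reactants: 3 2-methyl-2-[2-(phenylsulfinyl)ethyl]cyclohexane-1,3-dione
Product: 4 2-methyl-2-vinylcyclohexane-1,3-dione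
Conditions: toluene, CaCO3, 110 °C
Reagents that add atoms: none
Why: Thermal syn-elimination (Ei) of the sulfoxide through its only β-CH2 expels benzenesulfenic acid and leaves the vinyl group on the quaternary carbon.

Step 3
Reactants: 4 2-methyl-2-vinylcyclohexane-1,3-dione
Product: 5 (2R,3R)-3-hydroxy-2-methyl-2-vinylcyclohexan-1-one (hydroxyl cis to vinyl)
Conditions: (S)-Me-CBS (0.2 equiv), BH3·SMe2 (0.6 equiv, slow addition), THF, −20 °C; MeOH quench
Reagents that add atoms: none
Why: Corey–Bakshi–Shibata reduction desymmetrises the dione: the (S)-catalyst should give the R carbinol and hydride is expected to enter anti to the vinyl group, so the choice of carbonyl fixes quaternary C10 as R; the diastereomer with OH cis to methyl would be removed by chromatography.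

Step 4
Reactants: 5 (2R,3R)-3-hydroxy-2-methyl-2-vinylcyclohexan-1-one
Product: 6 (2R,3R)-2-methyl-3-(triethylsilyloxy)-2-vinylcyclohexan-1-one
Conditions: TESCl, imidazole, DMAP (cat.), DMF, rt
Reagents that add atoms: chlorotriethylsilane, CC[Si](Cl)(CC)CC
Why: Silylation of the secondary alcohol prevents retro-aldol cleavage of the β-hydroxy ketone and places a bulky group on the vinyl side of C9 for step 6.

Step 5
Reactants: 6 (2R,3R)-2-methyl-3-(triethylsilyloxy)-2-vinylcyclohexan-1-one; 7 ethynylmagnesium bromide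
Product: 9 (1R,2R,3R)-1-ethynyl-2-methyl-3-(triethylsilyloxy)-2-vinylcyclohexyl acetate (ethynyl cis to methyl; acetoxy cis to vinyl and silyloxy), via bromomagnesium alkoxide 8 (not isolated)
Conditions: 7 (1.5 equiv), THF, 0 °C to rt; then Ac2O, DMAP, rt
Reagents that add atoms: acetic anhydride, CC(=O)OC(C)=O
Why: Grignard 1,2-addition, expected by axial attack anti to the axial vinyl group, is followed by O-acylation of the tertiary alkoxide in the same flask; the new C5 centre is destroyed in step 6, so its configuration is not critical.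

Step 6
Reactants: 9 (1R,2R,3R)-1-ethynyl-2-methyl-3-(triethylsilyloxy)-2-vinylcyclohexyl acetate
Product: 10 4-acetoxy-9α-(triethylsilyloxy) tricycle with C4=C5 (enol acetate)
Conditions: PtCl2 (5 mol%), toluene, 80 °C
Reagents that add atoms: none
Why: Pt(II) binds the terminal alkyne, the acetate carbonyl attacks C4 (5-exo-dig) and the Rautenstrauch-type 1,2-acyloxy shift makes C5 sp2 and C3 a platinum carbenoid, which cyclopropanates the C10 vinyl group; this is the known Pt/Au cycloisomerisation of 1,5-enynes with a propargylic acetate to bicyclo[3.1.0]hex-2-en-2-yl acetates. The cyclopentene closes by C3–C1 bond formation (carbenoid carbon to the inner vinyl carbon, ring C3–C4–C5–C10–C1) and the cyclopropane by C3–C2 in the same [2+1] addition, so the 3/5 fusion is necessarily cis. C1 and C3 are set together relative to quaternary C10: the vinyl group should react in the rotamer with C2 on the methyl side, because the other rotamer drives C2 into C9 and its α-silyloxy group, which lies over that face of the forming five-membered ring. The step needs 1,2- rather than 1,3-acyloxy migration, which the terminal alkyne secures, and this facial selectivity. The C5 configuration of 9 is lost in the shift, so the trans arrangement of ethynyl and vinyl should not matter.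

Step 7
Reactants: 10 4-acetoxy-9α-(triethylsilyloxy) tricycle
Product: 12 4-(trifluoromethanesulfonyloxy)-9α-(triethylsilyloxy) tricycle with C4=C5 (vinyl triflate), via lithium enolate 11 (not isolated)
Conditions: MeLi (2.1 equiv), THF, −78 to 0 °C; then Comins' reagent, −78 °C to rt
Reagents that add atoms: N-(5-chloropyridin-2-yl)bis(trifluoromethanesulfonimide) (Comins' reagent), FC(F)(F)S(=O)(=O)N(c1ccc(Cl)cn1)S(=O)(=O)C(F)(F)F
Why: Methyllithium cleaves the enol acetate to the lithium enolate without moving the double bond, and O-sulfonylation gives the vinyl triflate, so the C4 oxygen handle is fixed as C4(OTf)=C5 and C5 stays sp2 through the stereodefining steps.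

Step 8
Reactants: 12 4-triflyloxy-9α-(triethylsilyloxy) tricycle
Product: 13 4-triflyloxy-9α-hydroxy tricycle with C4=C5
Conditions: PPTS (0.1 equiv), MeOH, rt
Reagents that add atoms: none
Why: Acid-catalysed methanolysis removes the triethylsilyl ether while the vinyl triflate and the cyclopropane should be inert to PPTS.

Step 9
Reactants: 13 4-triflyloxy-9α-hydroxy tricycle
Product: 14 4-triflyloxy-9-oxo tricycle with C4=C5
Conditions: Dess–Martin periodinane, NaHCO3, CH2Cl2, rt
Reagents that add atoms: none
Why: Dess–Martin oxidation of the hindered secondary alcohol gives the C9 ketone, which cannot conjugate with C4=C5 across quaternary C10.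

Step 10
Reactants: 14 4-triflyloxy-9-oxo tricycle
Product: 15 4-triflyloxy-9-(tert-butyldimethylsilyloxy) tricycle with C4=C5 and C8=C9 (silyl enol ether)
Conditions: TBSOTf, Et3N, CH2Cl2, 0 °C
Reagents that add atoms: tert-butyldimethylsilyl triflate, CC(C)(C)[Si](C)(C)OS(=O)(=O)C(F)(F)F
Why: Soft enolisation with silyl triflate and amine gives the silyl enol ether on the only enolisable side (C8), which prepares the 1,2-transposition of oxygen.

Step 11
Reactants: 15 4-triflyloxy-9-(tert-butyldimethylsilyloxy) tricycle with C8=C9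
Product: 17 4-triflyloxy-8α-hydroxy-9β-(tert-butyldimethylsilyloxy) tricycle with C4=C5, via alkylborane 16 (not isolated)
Conditions: BH3·THF, THF, 0 °C to rt; then 30% H2O2, aq. NaHCO3, 0 °C
Reagents that add atoms: hydrogen peroxide, OO
Why: Hydroboration–oxidation of the silyl enol ether places boron on C8 (β to oxygen) and hydrogen on C9 by syn addition from the α-face, anti to the pseudo-axial C14 methyl on the neighbouring carbon, which sets 9β-OTBS (the C9 configuration of the target) and 8α-OH; the electron-poor tetrasubstituted vinyl triflate should not react with borane.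

Step 12
Reactants: 17 4-triflyloxy-8α-hydroxy-9β-(tert-butyldimethylsilyloxy) tricycle
Product: 19 4-triflyloxy-9β-(tert-butyldimethylsilyloxy)-8-oxo tricycle with C4=C5 and C6=C7 (dienone), via C8 ketone 18 (not isolated)
Conditions: IBX (4 equiv), 4-methoxypyridine N-oxide (4 equiv), DMSO, 25 °C
Reagents that add atoms: none
Why: IBX oxidises the alcohol to the ketone and, as its N-oxide complex, dehydrogenates it at room temperature (IBX dehydrogenation) towards C7–C6, the only side with a β-hydrogen, giving the dienone conjugated with C4=C5.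

Step 13
Reactants: 19 dienone
Product: 20 7-iodo-4-triflyloxy-9β-(tert-butyldimethylsilyloxy)-8-oxo tricycle with C4=C5 and C6=C7
Conditions: I2 (3 equiv), pyridine/CH2Cl2, 0 °C to rt
Reagents that add atoms: iodine, II
Why: α-Iodination of the enone with iodine and pyridine (conjugate addition of pyridine, iodination of the enolate, elimination) puts iodine on C7 as the handle for the C7–C11 bond.

Step 14
Reactants: 20 7-iodo dienone
Product: 21 7-iodo-4-triflyloxy-8β-hydroxy-9β-(tert-butyldimethylsilyloxy) tricycle with C4=C5 and C6=C7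
Conditions: NaBH4, CeCl3·7H2O, MeOH, −40 °C
Reagents that add atoms: none
Why: Luche 1,2-reduction, in which hydride should attack C8 from the α-face because the β-face is shielded by the pseudo-axial C14 methyl (1,3 to C8), gives the 8β-alcohol that will tether C12.

Step 15
Reactants: 21 7-iodo-8β-alcohol; 22 methyl 2-bromopropanoate (racemic)
Product: 25 γ-lactone C12(=O)–O–C8 fused at C7–C8, with 4-triflyloxy, 9β-OTBS, C4=C5 and C6=C7, and C11 bearing H and CH3 (both C11 epimers), via zinc enolate 23 (not isolated), via hydroxy ester 24 (not isolated)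
Conditions: 22, Zn (TMSCl-activated), THF, 40 °C; then 21, Pd(PPh3)4 (5 mol%), THF/DMPU, 45 °C; then PPTS (cat.), CH2Cl2, rt
Reagents that add atoms: none
Why: Negishi-type coupling of a Reformatsky reagent with the alkenyl iodide forms C7–C11, Pd(PPh3)4 being expected to insert into C–I much faster than into the hindered tetrasubstituted triflate, and the γ-hydroxy ester closes to the lactone on mild acid treatment after the palladium step; C11 forms as a mixture that converges in step 16.

Step 16
Reactants: 25 γ-lactone (C11–H)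
Product: 26 γ-lactone with quaternary C11 bearing CH3 and CH2OH (C15), hydroxymethyl cis to H-8 and anti to C9
Conditions: LiHMDS (1.1 equiv), THF, −78 °C; CH2O (monomeric, from paraformaldehyde), −78 °C; NH4Cl
Reagents that add atoms: formaldehyde, C=O
Why: The lithium enolate of the β,γ-unsaturated lactone adds to formaldehyde at its α-carbon C11 (kinetic aldol of an extended lithium enolate) on the face anti to C9, the out-of-plane substituent of the neighbouring lactone carbon C8, which should set the quaternary C11 centre of the target.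

Step 17
Reactants: 26 hydroxymethyl lactone
Product: 28 γ-lactone with quaternary C11 bearing CH3 and CH2I, via neopentyl triflate 27 (not isolated)
Conditions: Tf2O, 2,6-lutidine, CH2Cl2, −78 °C; then NaI, DMF, 40 °C
Reagents that add atoms: sodium iodide, [Na+].[I-]
Why: The neopentyl alcohol is converted into its triflate and displaced by iodide (SN2, Finkelstein type), which is feasible at a neopentyl carbon with this leaving group; elimination is impossible because C11 is quaternary.

Step 18
Reactants: 28 iodo lactone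
Product: 30 methyl ester with free 8β-OH: C7 bears C11(CH3)(CO2CH3)(CH2I), with 4-triflyloxy, 9β-OTBS, C4=C5 and C6=C7, via lithium carboxylate 29 (not isolated)
Conditions: LiOH·H2O (2 equiv), THF/H2O, 0 °C; concentrate; MeI, DMF, rt
Reagents that add atoms: lithium hydroxide, [Li+].[OH-]; iodomethane, CI
Why: Saponification of the γ-lactone at 0 °C, expected to be faster than attack of hydroxide on the vinyl triflate, and O-alkylation of the carboxylate with iodomethane under non-acidic conditions give the hydroxy ester, which is oxidised at once because it can relactonise.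

Step 19
Reactants: 30 hydroxy ester
Product: 31 monomer: 4-triflyloxy-9β-(tert-butyldimethylsilyloxy)-8-oxo tricycle with C4=C5 and C6=C7, C7 bearing C11(CH3)(CO2CH3)(CH2I)
Conditions: Dess–Martin periodinane, NaHCO3, CH2Cl2, 0 °C to rt
Reagents that add atoms: none
Why: Dess–Martin oxidation of the allylic alcohol gives the C8 ketone and restores the dienone, which ends the temporary lactone tether.

Step 20
Reactants: 31 monomer (two molecules)
Product: 34 9,9'-bis-O-(tert-butyldimethylsilyl)cycloshizukaol A, via alkylzinc iodide 32 (not isolated), via open-chain dimer 33 (not isolated)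
Conditions: Zn dust (1,2-dibromoethane, TMSCl), DMF, 25 °C; then slow addition to Pd2(dba)3 (5 mol%), SPhos (10 mol%), DMF/THF, 45 °C, about 2 mM
Reagents that add atoms: none
Why: Zinc inserts into the neopentyl C–I bond with assistance of the β-ester (a zinc homoenolate), and Negishi alkyl–alkenyl coupling joins C15 of one molecule to C4 of another and then closes the 12-membered ring by the same coupling; the alkylpalladium has no β-hydrogen, the s-trans C4=C5–C6=C7 unit keeps C4 and C11 of one half too far apart to close on itself, so the head-to-tail cyclodimer is the smallest possible ring, and slow addition at high dilution should favour it over oligomers; no stereocentre is formed.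

Step 21
Reactants: 34 bis-silyl ether
Product: 35 cycloshizukaol A
Conditions: HF·pyridine, THF/pyridine, 0 °C to rt
Reagents that add atoms: none
Why: Fluoride-mediated desilylation under mildly acidic conditions removes both silyl ethers without epimerising the α-ketols.

**Compound list**

1 | 2-methylcyclohexane-1,3-dione | CC1C(=O)CCCC1=O | starting material
2 | phenyl vinyl sulfoxide | C=CS(=O)c1ccccc1 | starting material
3 | 2-methyl-2-[2-(phenylsulfinyl)ethyl]cyclohexane-1,3-dione (racemic at S) | CC1(CCS(=O)c2ccccc2)C(=O)CCCC1=O | intermediate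
4 | 2-methyl-2-vinylcyclohexane-1,3-dione | CC1(C=C)C(=O)CCCC1=O | intermediate
5 | (2R,3R)-3-hydroxy-2-methyl-2-vinylcyclohexan-1-one | O=C1CCC[C@@H](O)[C@@]1(C)C=C | intermediate
6 | (2R,3R)-2-methyl-3-(triethylsilyloxy)-2-vinylcyclohexan-1-one | O=C1CCC[C@@H](O[Si](CC)(CC)CC)[C@@]1(C)C=C | intermediate
7 | ethynylmagnesium bromide | C#C[Mg]Br | starting material
8 | bromomagnesium alkoxide of the ethynyl carbinol (not isolated) | C#C[C@]1(O[Mg]Br)CCC[C@@H](O[Si](CC)(CC)CC)[C@@]1(C)C=C | intermediate
9 | (1R,2R,3R)-1-ethynyl-2-methyl-3-(triethylsilyloxy)-2-vinylcyclohexyl acetate | C#C[C@]1(OC(C)=O)CCC[C@@H](O[Si](CC)(CC)CC)[C@@]1(C)C=C | intermediate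
10 | 4-acetoxy-9α-(triethylsilyloxy) tricycle, C4=C5 | CC(=O)OC1=C2CCC[C@@H](O[Si](CC)(CC)CC)[C@@]2(C)[C@@H]2C[C@H]12 | intermediate
11 | lithium enolate of the C4 ketone (not isolated) | [Li]OC1=C2CCC[C@@H](O[Si](CC)(CC)CC)[C@@]2(C)[C@@H]2C[C@H]12 | intermediate
12 | 4-triflyloxy-9α-(triethylsilyloxy) tricycle, C4=C5 | FC(F)(F)S(=O)(=O)OC1=C2CCC[C@@H](O[Si](CC)(CC)CC)[C@@]2(C)[C@@H]2C[C@H]12 | intermediate
13 | 4-triflyloxy-9α-hydroxy tricycle, C4=C5 | FC(F)(F)S(=O)(=O)OC1=C2CCC[C@@H](O)[C@@]2(C)[C@@H]2C[C@H]12 | intermediate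
14 | 4-triflyloxy-9-oxo tricycle, C4=C5 | FC(F)(F)S(=O)(=O)OC1=C2CCCC(=O)[C@@]2(C)[C@@H]2C[C@H]12 | intermediate
15 | 4-triflyloxy-9-(tert-butyldimethylsilyloxy) tricycle, C4=C5 and C8=C9 | FC(F)(F)S(=O)(=O)OC1=C2CCC=C(O[Si](C)(C)C(C)(C)C)[C@@]2(C)[C@@H]2C[C@H]12 | intermediate
16 | 8α-boryl-9β-(tert-butyldimethylsilyloxy) tricycle (not isolated) | FC(F)(F)S(=O)(=O)OC1=C2CC[C@@H](B)[C@H](O[Si](C)(C)C(C)(C)C)[C@@]2(C)[C@@H]2C[C@H]12 | intermediate
17 | 4-triflyloxy-8α-hydroxy-9β-(tert-butyldimethylsilyloxy) tricycle, C4=C5 | FC(F)(F)S(=O)(=O)OC1=C2CC[C@@H](O)[C@H](O[Si](C)(C)C(C)(C)C)[C@@]2(C)[C@@H]2C[C@H]12 | intermediate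
18 | 4-triflyloxy-9β-(tert-butyldimethylsilyloxy)-8-oxo tricycle, C4=C5 (not isolated) | FC(F)(F)S(=O)(=O)OC1=C2CCC(=O)[C@H](O[Si](C)(C)C(C)(C)C)[C@@]2(C)[C@@H]2C[C@H]12 | intermediate
19 | 4-triflyloxy-9β-(tert-butyldimethylsilyloxy)-8-oxo tricycle, C4=C5 and C6=C7 | FC(F)(F)S(=O)(=O)OC1=C2C=CC(=O)[C@H](O[Si](C)(C)C(C)(C)C)[C@@]2(C)[C@@H]2C[C@H]12 | intermediate
20 | 7-iodo derivative of 19 | FC(F)(F)S(=O)(=O)OC1=C2C=C(I)C(=O)[C@H](O[Si](C)(C)C(C)(C)C)[C@@]2(C)[C@@H]2C[C@H]12 | intermediate
21 | 7-iodo-4-triflyloxy-8β-hydroxy-9β-(tert-butyldimethylsilyloxy) tricycle, C4=C5 and C6=C7 | FC(F)(F)S(=O)(=O)OC1=C2C=C(I)[C@H](O)[C@H](O[Si](C)(C)C(C)(C)C)[C@@]2(C)[C@@H]2C[C@H]12 | intermediate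
22 | methyl 2-bromopropanoate (racemic) | CC(Br)C(=O)OC | starting material
23 | bromozinc enolate of methyl propanoate, Reformatsky reagent (not isolated) | CC([Zn]Br)C(=O)OC | intermediate
24 | 8β-hydroxy methyl ester with C7–CH(CH3)CO2CH3 (not isolated) | FC(F)(F)S(=O)(=O)OC1=C2C=C(C(C)C(=O)OC)[C@H](O)[C@H](O[Si](C)(C)C(C)(C)C)[C@@]2(C)[C@@H]2C[C@H]12 | intermediate
25 | 12,8β-γ-lactone, C11 with H and CH3 (C11 epimers), C4=C5 and C6=C7 | FC(F)(F)S(=O)(=O)OC1=C2C=C3[C@H](OC(=O)C3C)[C@H](O[Si](C)(C)C(C)(C)C)[C@@]2(C)[C@@H]2C[C@H]12 | intermediate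
26 | 12,8β-γ-lactone, C11 with CH3 and CH2OH (CH2OH cis to H-8) | FC(F)(F)S(=O)(=O)OC1=C2C=C3[C@H](OC(=O)[C@]3(C)CO)[C@H](O[Si](C)(C)C(C)(C)C)[C@@]2(C)[C@@H]2C[C@H]12 | intermediate
27 | C15 triflate of 26 (not isolated) | FC(F)(F)S(=O)(=O)OC1=C2C=C3[C@H](OC(=O)[C@]3(C)COS(=O)(=O)C(F)(F)F)[C@H](O[Si](C)(C)C(C)(C)C)[C@@]2(C)[C@@H]2C[C@H]12 | intermediate
28 | 12,8β-γ-lactone, C11 with CH3 and CH2I | FC(F)(F)S(=O)(=O)OC1=C2C=C3[C@H](OC(=O)[C@]3(C)CI)[C@H](O[Si](C)(C)C(C)(C)C)[C@@]2(C)[C@@H]2C[C@H]12 | intermediate
29 | lithium carboxylate of the opened lactone (not isolated) | FC(F)(F)S(=O)(=O)OC2=C3C=C([C@H](O)[C@H](O[Si](C)(C)C(C)(C)C)[C@@]3(C)[C@@H]3C[C@H]23)[C@](C)(C(=O)[O-])CI.[Li+] | intermediate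
30 | 8β-hydroxy methyl ester with C11(CH3)(CO2CH3)(CH2I) | FC(F)(F)S(=O)(=O)OC2=C3C=C([C@H](O)[C@H](O[Si](C)(C)C(C)(C)C)[C@@]3(C)[C@@H]3C[C@H]23)[C@](C)(C(=O)OC)CI | intermediate
31 | monomer: 8-oxo dienyl triflate with C11(CH3)(CO2CH3)(CH2I) | FC(F)(F)S(=O)(=O)OC2=C3C=C(C(=O)[C@H](O[Si](C)(C)C(C)(C)C)[C@@]3(C)[C@@H]3C[C@H]23)[C@](C)(C(=O)OC)CI | intermediate
32 | alkylzinc iodide of 31 (not isolated) | FC(F)(F)S(=O)(=O)OC2=C3C=C(C(=O)[C@H](O[Si](C)(C)C(C)(C)C)[C@@]3(C)[C@@H]3C[C@H]23)[C@](C)(C(=O)OC)C[Zn]I | intermediate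
33 | open-chain head-to-tail dimer with one triflate and one CH2ZnI (not isolated) | FC(F)(F)S(=O)(=O)OC2=C3C=C(C(=O)[C@H](O[Si](C)(C)C(C)(C)C)[C@@]3(C)[C@@H]3C[C@H]23)[C@](C)(C(=O)OC)CC2=C3C=C(C(=O)[C@H](O[Si](C)(C)C(C)(C)C)[C@@]3(C)[C@@H]3C[C@H]23)[C@](C)(C(=O)OC)C[Zn]I | intermediate
34 | 9,9'-bis-O-(tert-butyldimethylsilyl)cycloshizukaol A | COC(=O)[C@]1(C)CC2=C3C=C(C(=O)[C@H](O[Si](C)(C)C(C)(C)C)[C@@]3(C)[C@@H]3C[C@H]23)[C@](C)(C(=O)OC)CC2=C3C=C1C(=O)[C@H](O[Si](C)(C)C(C)(C)C)[C@@]3(C)[C@@H]1C[C@H]21 | intermediate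
35 | cycloshizukaol A | COC(=O)[C@]1(C)CC2=C3C=C(C(=O)[C@H](O)[C@@]3(C)[C@@H]3C[C@H]23)[C@](C)(C(=O)OC)CC2=C3C=C1C(=O)[C@H](O)[C@@]3(C)[C@@H]1C[C@H]21 | target

**Step count and risks**

Total step count: 21. Longest linear sequence: 21 steps (from 1; the last C–C bond-forming step joins two molecules of the same intermediate).

Steps most likely to fail:

Step 20 (cyclodimerisation). Chain growth to open-chain oligomers may outrun the second, ring-closing coupling, and the zinc reagent may be protonated before it couples. The fallback separates the two couplings and sets out from 26 and 31. Lactone 26 is opened and methylated as in step 18 to the diol methyl ester F1, and MnO2 (which oxidises only the allylic alcohol) gives the hydroxymethyl dienone triflate F2, which carries no iodide. Zinc reagent 32 (from 31) is added slowly to an excess of F2 under the Negishi conditions, which should give the open-chain dimer alcohol F3 with one triflate and one CH2OH. Tf2O/2,6-lutidine and then NaI convert it into the open-chain dimer iodide F4. Zinc insertion into F4 gives 33, and palladium at high dilution then closes the ring in a purely intramolecular coupling, returning to the route at 34.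

Step 16 (hydroxymethylation). Formaldehyde may be attacked by C6, the γ-terminus of the extended enolate, or may approach both faces of C11. The fallback builds the quaternary centre by carbopalladation instead of enolate chemistry and sets out from 21. Acylation with methacryloyl chloride (Et3N, DMAP) gives the 8β-methacrylate F5. A palladium-catalysed Heck cyclisation with iodine transfer (carboiodination; Pd(P(t-Bu)3)2, toluene, 90 °C, a catalyst that prefers C–I to C–OTf) adds C7–Pd 5-exo to the methacrylate, which the C8 oxygen tether delivers from the β-face. The neopentyl palladium has no β-hydrogen and re-forms a C–I bond, and the tether geometry places CH2I anti to C9. The product is iodo lactone 28, where the route is rejoined with steps 15–17 replaced.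

Step 6 (key cycloisomerisation). A competing 1,3-acyloxy shift to an allenyl acetate, ionisation of the tertiary acetate, or cyclopropanation on the C9 face of the vinyl group would erode the step. The fallback is the classical carbenoid route to the same two rings and sets out from 6. Wittig homologation with methoxymethylenetriphenylphosphorane and mild enol ether hydrolysis give aldehyde F6, Pinnick oxidation gives acid F7, and oxalyl chloride followed by diazomethane gives diazoketone F8. Rh2(OAc)4 (or Cu(acac)2) closes the cyclopropane and the cyclopentanone by intramolecular cyclopropanation of the vinyl group to the tricyclic C4 ketone F9, with the same control of the vinyl face by C10 and the 9α-silyloxy group. KHMDS and Comins' reagent convert F9 (either C5 epimer) into vinyl triflate 12, where the route is rejoined.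

Further compounds

F1 | step 20 | diol methyl ester: 8β-hydroxy, C11(CH3)(CO2CH3)(CH2OH), 4-triflyloxy, 9β-OTBS, C4=C5 and C6=C7 | FC(F)(F)S(=O)(=O)OC2=C3C=C([C@H](O)[C@H](O[Si](C)(C)C(C)(C)C)[C@@]3(C)[C@@H]3C[C@H]23)[C@](C)(C(=O)OC)CO
F2 | step 20 | hydroxymethyl dienone triflate: 8-oxo, C11(CH3)(CO2CH3)(CH2OH) | FC(F)(F)S(=O)(=O)OC2=C3C=C(C(=O)[C@H](O[Si](C)(C)C(C)(C)C)[C@@]3(C)[C@@H]3C[C@H]23)[C@](C)(C(=O)OC)CO
F3 | step 20 | open-chain dimer alcohol (one C4 triflate, one C15 hydroxyl) | FC(F)(F)S(=O)(=O)OC2=C3C=C(C(=O)[C@H](O[Si](C)(C)C(C)(C)C)[C@@]3(C)[C@@H]3C[C@H]23)[C@](C)(C(=O)OC)CC2=C3C=C(C(=O)[C@H](O[Si](C)(C)C(C)(C)C)[C@@]3(C)[C@@H]3C[C@H]23)[C@](C)(C(=O)OC)CO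
F4 | step 20 | open-chain dimer iodide (one C4 triflate, one C15 iodide) | FC(F)(F)S(=O)(=O)OC2=C3C=C(C(=O)[C@H](O[Si](C)(C)C(C)(C)C)[C@@]3(C)[C@@H]3C[C@H]23)[C@](C)(C(=O)OC)CC2=C3C=C(C(=O)[C@H](O[Si](C)(C)C(C)(C)C)[C@@]3(C)[C@@H]3C[C@H]23)[C@](C)(C(=O)OC)CI
F5 | step 16 | 8β-methacrylate of iodo alcohol 21 | FC(F)(F)S(=O)(=O)OC1=C2C=C(I)[C@H](OC(=O)C(C)=C)[C@H](O[Si](C)(C)C(C)(C)C)[C@@]2(C)[C@@H]2C[C@H]12
F6 | step 6 | 2-methyl-3-(triethylsilyloxy)-2-vinylcyclohexane-1-carbaldehyde (C1 epimers) | O=CC1CCC[C@@H](O[Si](CC)(CC)CC)[C@@]1(C)C=C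
F7 | step 6 | 2-methyl-3-(triethylsilyloxy)-2-vinylcyclohexane-1-carboxylic acid | OC(=O)C1CCC[C@@H](O[Si](CC)(CC)CC)[C@@]1(C)C=C
F8 | step 6 | diazomethyl ketone of F7 | [N-]=[N+]=CC(=O)C1CCC[C@@H](O[Si](CC)(CC)CC)[C@@]1(C)C=C
F9 | step 6 | 4-oxo-9α-(triethylsilyloxy) tricycle with H-5 (either C5 epimer) | O=C1C2CCC[C@@H](O[Si](CC)(CC)CC)[C@@]2(C)[C@@H]2C[C@H]12
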